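**Retrosynthetic overview**

1. Locants follow the avarane skeleton: ring A = C1–C5 + C10, ring B = C5–C10, C11 = exocyclic CH2 on C4, C15 = benzylic CH2 on C9. Enabling feature: the methylidene carbon C4 is bonded to the methyl-bearing ring-fusion carbon C5, whose methyl is trans to H at C10, and C9 is quaternary. This is the trace of a tertiary C9 radical adding to C10 of an E-C5(CH3)=C10H alkene, followed by the C5 radical adding to the inner carbon of a terminal alkyne C4≡C11.
2. Key disconnection: C9–C10 (ring B, closed first, 6-endo) and C4–C5 (ring A, closed second, 6-exo-dig) in one reductive decarboxylative radical bicyclisation of an acyclic dienyne N-acyloxyphthalimide. Only C8 is stereogenic in the precursor, and CO2 is the traceless activating group.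
3. Acid precursor: C9–C15 by C-alkylation of a carboxylic acid enediolate with a benzylic bromide, C9–CH3 by enolate methylation, C8 by copper-catalysed asymmetric conjugate methylation of an E-enoate.
4. Fragment 1 (chain): E-C5=C10 alkene by Johnson–Claisen rearrangement of the adduct of methacrolein and a silylpentynyl Grignard reagent. Fragment 2 (arene): from methyl 3-bromo-4-hydroxy-5-methoxybenzoate by demethylation, silylation, Negishi methylation and benzylic bromination.
5. End game: fluoride removal of the two aryl silyl ethers, with no acid near the exocyclic alkene.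

Key step: step 14

Remark: C2 of compounds 12, 13, 20 and 21 (the future C9) is carried as both epimers, because it becomes a planar radical in step 14.
Remark: open-shell intermediates and metal salts of products that exist only until work-up are treated as mechanism and carry no number; species generated in a separate stage before the next reagent is added are numbered.
Remark: the facial sense assigned to (S)-Tol-BINAP in step 5 is taken from memory of how linear E-enoates behave and is not certain; if a pilot run gives the 3R product, the antipodal ligand is used.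
Remark: compounds 1, 2 and 14 and all reagents are taken as commercially available.

**Route**

Step 1
Reactants: 1 (5-chloropent-1-yn-1-yl)trimethylsilane; 2 methacrolein
Product: 4 (3RS)-2-methyl-8-(trimethylsilyl)oct-1-en-7-yn-3-ol, via Grignard reagent 3 (not isolated)
Conditions: Mg, I2 (cat.), THF, 65 °C; then 2, −78 → 0 °C; aq. NH4Cl
Reagents that add atoms: none
Why: Grignard 1,2-addition to the enal carbonyl; the carbinol centre is formed racemic on purpose because it is destroyed in step 2.

Step 2
Reactants: 4 (3RS)-2-methyl-8-(trimethylsilyl)oct-1-en-7-yn-3-ol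
Product: 7 ethyl (4E)-4-methyl-10-(trimethylsilyl)dec-4-en-9-ynoate, via mixed orthoester 5 (not isolated), via ketene acetal 6 (not isolated)
Conditions: MeC(OEt)3 (6 equiv), EtCO2H (5 mol %), 140 °C, EtOH distilled off
Reagents that add atoms: triethyl orthoacetate, CCOC(C)(OCC)OCC
Why: Johnson–Claisen rearrangement through a chair transition state with the alkynylpropyl chain equatorial should give the E trisubstituted alkene that later encodes the trans ring fusion; no stereocentre remains.

Step 3
Reactants: 7 ethyl (4E)-4-methyl-10-(trimethylsilyl)dec-4-en-9-ynoate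
Product: 8 (4E)-4-methyl-10-(trimethylsilyl)dec-4-en-9-ynal
Conditions: i-Bu2AlH (1.1 equiv), CH2Cl2, −78 °C; MeOH, aq. potassium sodium tartrate
Reagents that add atoms: none
Why: Partial ester reduction with diisobutylaluminium hydride, whose tetrahedral aluminium acetal is stable at −78 °C and releases the aldehyde only on work-up; no stereocentre is formed.

Step 4
Reactants: 8 (4E)-4-methyl-10-(trimethylsilyl)dec-4-en-9-ynal
Product: 9 methyl (2E,6E)-6-methyl-12-(trimethylsilyl)dodeca-2,6-dien-11-ynoate
Conditions: Ph3P=CHCO2Me (1.3 equiv), CH2Cl2, 23 °C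
Reagents that add atoms: methyl (triphenylphosphoranylidene)acetate, COC(=O)C=P(c1ccccc1)(c1ccccc1)c1ccccc1
Why: Wittig olefination with a stabilised ylide should give the E enoate needed for face-selective conjugate addition; no stereocentre is formed.

Step 5
Reactants: 9 methyl (2E,6E)-6-methyl-12-(trimethylsilyl)dodeca-2,6-dien-11-ynoate
Product: 10 methyl (3S,6E)-3,6-dimethyl-12-(trimethylsilyl)dodec-6-en-11-ynoate
Conditions: MeMgBr (3 equiv), CuI (3 mol %), (S)-Tol-BINAP (4.5 mol %), t-BuOMe, −40 °C; aq. NH4Cl
Reagents that add atoms: methylmagnesium bromide, C[Mg]Br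
Why: Copper-catalysed asymmetric conjugate addition of a Grignard reagent to a linear E enoate, in which the chiral bisphosphine–copper complex delivers methyl to the Si face of C3 and so sets the 3S centre (the future C8), the only stereocentre carried into the key step.

Step 6
Reactants: 10 methyl (3S,6E)-3,6-dimethyl-12-(trimethylsilyl)dodec-6-en-11-ynoate
Product: 12 methyl (2RS,3S,6E)-2,3,6-trimethyl-12-(trimethylsilyl)dodec-6-en-11-ynoate, via lithium enolate 11 (not isolated)
Conditions: LiN(i-Pr)2 (1.15 equiv), THF, −78 °C; MeI (2 equiv), −78 → −20 °C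
Reagents that add atoms: iodomethane, CI
Why: Ester enolate alkylation; the new C2 centre is formed without control, which is harmless because this carbon becomes a planar radical in step 14, and C3 is not acidic.

Step 7
Reactants: 12 methyl (2RS,3S,6E)-2,3,6-trimethyl-12-(trimethylsilyl)dodec-6-en-11-ynoate
Product: 13 (2RS,3S,6E)-2,3,6-trimethyldodec-6-en-11-ynoic acid
Conditions: LiOH·H2O (6 equiv), THF/MeOH/H2O, 50 °C; then 1 M HCl to pH 3
Reagents that add atoms: lithium hydroxide, [Li+].[OH-]
Why: Saponification with hydroxide-mediated protodesilylation of the alkynylsilane in the same pot; the 3S centre is beta to the carboxyl group and cannot epimerise.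

Step 8
Reactants: 14 methyl 3-bromo-4-hydroxy-5-methoxybenzoate
Product: 15 methyl 3-bromo-4,5-dihydroxybenzoate
Conditions: BBr3 (2.2 equiv), CH2Cl2, −78 → 0 °C; H2O
Reagents that add atoms: none
Why: Lewis acid cleavage of an aryl methyl ether with BBr3, which should be fast for a guaiacol-type ether at temperatures at which the methyl benzoate survives; no stereocentre.

Step 9
Reactants: 15 methyl 3-bromo-4,5-dihydroxybenzoate
Product: 16 methyl 3-bromo-4,5-bis[(tert-butyldimethylsilyl)oxy]benzoate
Conditions: TBSCl (2.6 equiv), imidazole (5 equiv), DMF, 40 °C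
Reagents that add atoms: tert-butyldimethylsilyl chloride, CC(C)(C)[Si](C)(C)Cl
Why: Silylation of both phenols; silyl ethers are chosen because fluoride removes them at the end without acid that could isomerise the exocyclic alkene.

Step 10
Reactants: 16 methyl 3-bromo-4,5-bis[(tert-butyldimethylsilyl)oxy]benzoate
Product: 17 methyl 3,4-bis[(tert-butyldimethylsilyl)oxy]-5-methylbenzoate
Conditions: MeZnCl (1.5 equiv), Pd[P(t-Bu)3]2 (3 mol %), THF, 50 °C
Reagents that add atoms: methylzinc chloride, C[Zn]Cl
Why: Negishi cross-coupling of an aryl bromide, run without base so that the aryl silyl ethers and the ester should be untouched; no stereocentre.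

Step 11
Reactants: 17 methyl 3,4-bis[(tert-butyldimethylsilyl)oxy]-5-methylbenzoate
Product: 18 methyl 3-(bromomethyl)-4,5-bis[(tert-butyldimethylsilyl)oxy]benzoate
Conditions: NBS (1.05 equiv), AIBN (5 mol %), PhCF3, 80 °C
Reagents that add atoms: N-bromosuccinimide, O=C1CCC(=O)N1Br
Why: Wohl–Ziegler bromination at the only benzylic C–H position, with ring bromination disfavoured by the ester and the radical conditions; no stereocentre.

Step 12
Reactants: 13 (2RS,3S,6E)-2,3,6-trimethyldodec-6-en-11-ynoic acid; 18 methyl 3-(bromomethyl)-4,5-bis[(tert-butyldimethylsilyl)oxy]benzoate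
Product: 20 (2RS,3S,6E)-2-({2,3-bis[(tert-butyldimethylsilyl)oxy]-5-(methoxycarbonyl)phenyl}methyl)-2,3,6-trimethyldodec-6-en-11-ynoic acid, via trilithium salt 19 (not isolated)
Conditions: LiN(i-Pr)2 (3.2 equiv), THF, 0 → 40 °C; then 18 (1.0 equiv), −78 → −20 °C; dil. HCl to pH 4
Reagents that add atoms: none
Why: C-alkylation of a carboxylic acid enediolate by a benzylic bromide should form the quaternary carbon (both epimers are acceptable), while the lithium acetylide stays inert in THF at low temperature and the benzylic bromide reacts faster than the aryl ester.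

Step 13
Reactants: 20 (2RS,3S,6E)-2-({2,3-bis[(tert-butyldimethylsilyl)oxy]-5-(methoxycarbonyl)phenyl}methyl)-2,3,6-trimethyldodec-6-en-11-ynoic acid
Product: 21 1,3-dioxoisoindolin-2-yl (2RS,3S,6E)-2-({2,3-bis[(tert-butyldimethylsilyl)oxy]-5-(methoxycarbonyl)phenyl}methyl)-2,3,6-trimethyldodec-6-en-11-ynoate
Conditions: N-hydroxyphthalimide (1.2 equiv), DIC (1.3 equiv), DMAP (10 mol %), CH2Cl2, 23 °C
Reagents that add atoms: N-hydroxyphthalimide, O=C1c2ccccc2C(=O)N1O
Why: Steglich-type carbodiimide esterification should give the redox-active N-acyloxyphthalimide under neutral conditions that spare the silyl ethers and the alkyne; no stereocentre changes.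

Step 14
Reactants: 21 1,3-dioxoisoindolin-2-yl (2RS,3S,6E)-2-({2,3-bis[(tert-butyldimethylsilyl)oxy]-5-(methoxycarbonyl)phenyl}methyl)-2,3,6-trimethyldodec-6-en-11-ynoate
Product: 22 methyl 3,4-bis[(tert-butyldimethylsilyl)oxy]-5-{[(1R,2S,4aS,8aS)-1,2,4a-trimethyl-5-methylidenedecahydronaphthalen-1-yl]methyl}benzoate
Conditions: Ru(bpy)3(PF6)2 (2 mol %), Hantzsch ester (1.5 equiv, added over 8 h), CH2Cl2 (0.005 M), blue LEDs, 35 °C
Reagents that add atoms: none
Why: The photoexcited divalent ruthenium complex is reduced by the Hantzsch ester, and the resulting monovalent ruthenium transfers an electron to the N-acyloxyphthalimide, which loses phthalimide anion and CO2 to give the tertiary C9 radical (both C9 epimers of 21 converge on this planar radical); it adds 6-endo-trig to C10 of the E alkene (ring B), the new tertiary C5 radical adds 6-exo-dig to the inner carbon of the terminal alkyne (ring A, the C4–C5 bond), and the sigma-vinyl radical takes a hydrogen atom from the Hantzsch ester to leave the exocyclic methylene. The closest known reactions are reductive decarboxylative C–C bond formations of tertiary radicals from N-acyloxyphthalimides under the same photoredox conditions, all-trans radical polyene cyclisations in which tertiary radicals add 6-endo to unactivated trisubstituted alkenes, and alkyne-terminated tin hydride cascades that leave an exocyclic methylene next to a quaternary carbon. Ring B should close through a chair transition state with the C8 methyl equatorial, so the existing C8 centre selects the alkene face, while at the planar C9 radical the bulky silyloxy-arylmethyl group takes the outside (equatorial) site and the methyl the axial site. The E geometry of the alkene places the alkynyl chain equatorial and H axial at C10, and closure of ring A in the chair–chair arrangement puts the new C5–C4 bond equatorial and the C5 methyl axial, which is the trans ring fusion. The selectivities needed are 6-endo over 5-exo (5-exo would have to join two fully substituted carbons), exo over endo attack on the alkyne (favoured by the unsubstituted alkyne terminus), and cyclisation over premature hydrogen transfer, which is favoured by high dilution and slow addition of a donor expected to react sluggishly with nucleophilic alkyl radicals but rapidly with the sigma-vinyl radical.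

Step 15
Reactants: 22 methyl 3,4-bis[(tert-butyldimethylsilyl)oxy]-5-{[(1R,2S,4aS,8aS)-1,2,4a-trimethyl-5-methylidenedecahydronaphthalen-1-yl]methyl}benzoate
Product: 23 dictyoceratin A, methyl 3,4-dihydroxy-5-{[(1R,2S,4aS,8aS)-1,2,4a-trimethyl-5-methylidenedecahydronaphthalen-1-yl]methyl}benzoate
Conditions: KHF2 (4 equiv), MeOH, 23 °C, argon
Reagents that add atoms: none
Why: Fluoride-mediated cleavage of aryl silyl ethers is selective and non-acidic, so the methyl ester, the exocyclic alkene and all four stereocentres should be untouched.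

**Compound list**

1 | (5-chloropent-1-yn-1-yl)trimethylsilane | C[Si](C)(C)C#CCCCCl | starting material
2 | methacrolein (2-methylprop-2-enal) | C=C(C)C=O | starting material
3 | [5-(trimethylsilyl)pent-4-yn-1-yl]magnesium chloride | C[Si](C)(C)C#CCCC[Mg]Cl | intermediate (not isolated)
4 | (3RS)-2-methyl-8-(trimethylsilyl)oct-1-en-7-yn-3-ol | C=C(C)C(O)CCCC#C[Si](C)(C)C | intermediate
5 | [6-(1,1-diethoxyethoxy)-7-methyloct-7-en-1-yn-1-yl]trimethylsilane (mixed orthoester) | CCOC(C)(OCC)OC(C(C)=C)CCCC#C[Si](C)(C)C | intermediate (not isolated)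
6 | {6-[(1-ethoxyethenyl)oxy]-7-methyloct-7-en-1-yn-1-yl}trimethylsilane (ketene acetal) | C=C(OCC)OC(C(C)=C)CCCC#C[Si](C)(C)C | intermediate (not isolated)
7 | ethyl (4E)-4-methyl-10-(trimethylsilyl)dec-4-en-9-ynoate | CCOC(=O)CC/C(C)=C/CCCC#C[Si](C)(C)C | intermediate
8 | (4E)-4-methyl-10-(trimethylsilyl)dec-4-en-9-ynal | O=CCC/C(C)=C/CCCC#C[Si](C)(C)C | intermediate
9 | methyl (2E,6E)-6-methyl-12-(trimethylsilyl)dodeca-2,6-dien-11-ynoate | COC(=O)/C=C/CC/C(C)=C/CCCC#C[Si](C)(C)C | intermediate
10 | methyl (3S,6E)-3,6-dimethyl-12-(trimethylsilyl)dodec-6-en-11-ynoate | COC(=O)C[C@@H](C)CC/C(C)=C/CCCC#C[Si](C)(C)C | intermediate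
11 | lithium enolate of 10, lithium (3S,6E)-1-methoxy-3,6-dimethyl-12-(trimethylsilyl)dodeca-1,6-dien-11-yn-1-olate | COC(O[Li])=C[C@@H](C)CC/C(C)=C/CCCC#C[Si](C)(C)C | intermediate (not isolated)
12 | methyl (2RS,3S,6E)-2,3,6-trimethyl-12-(trimethylsilyl)dodec-6-en-11-ynoate | COC(=O)C(C)[C@@H](C)CC/C(C)=C/CCCC#C[Si](C)(C)C | intermediate
13 | (2RS,3S,6E)-2,3,6-trimethyldodec-6-en-11-ynoic acid | OC(=O)C(C)[C@@H](C)CC/C(C)=C/CCCC#C | intermediate
14 | methyl 3-bromo-4-hydroxy-5-methoxybenzoate | COC(=O)c1cc(Br)c(O)c(OC)c1 | starting material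
15 | methyl 3-bromo-4,5-dihydroxybenzoate | COC(=O)c1cc(Br)c(O)c(O)c1 | intermediate
16 | methyl 3-bromo-4,5-bis[(tert-butyldimethylsilyl)oxy]benzoate | COC(=O)c1cc(Br)c(O[Si](C)(C)C(C)(C)C)c(O[Si](C)(C)C(C)(C)C)c1 | intermediate
17 | methyl 3,4-bis[(tert-butyldimethylsilyl)oxy]-5-methylbenzoate | COC(=O)c1cc(C)c(O[Si](C)(C)C(C)(C)C)c(O[Si](C)(C)C(C)(C)C)c1 | intermediate
18 | methyl 3-(bromomethyl)-4,5-bis[(tert-butyldimethylsilyl)oxy]benzoate | COC(=O)c1cc(CBr)c(O[Si](C)(C)C(C)(C)C)c(O[Si](C)(C)C(C)(C)C)c1 | intermediate
19 | trilithium salt of 13 (enediolate and acetylide) | [Li]OC(O[Li])=C(C)[C@@H](C)CC/C(C)=C/CCCC#C[Li] | intermediate (not isolated)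
20 | (2RS,3S,6E)-2-({2,3-bis[(tert-butyldimethylsilyl)oxy]-5-(methoxycarbonyl)phenyl}methyl)-2,3,6-trimethyldodec-6-en-11-ynoic acid | OC(=O)C(C)(Cc1cc(C(=O)OC)cc(O[Si](C)(C)C(C)(C)C)c1O[Si](C)(C)C(C)(C)C)[C@@H](C)CC/C(C)=C/CCCC#C | intermediate
21 | 1,3-dioxoisoindolin-2-yl (2RS,3S,6E)-2-({2,3-bis[(tert-butyldimethylsilyl)oxy]-5-(methoxycarbonyl)phenyl}methyl)-2,3,6-trimethyldodec-6-en-11-ynoate | O=C(ON1C(=O)c2ccccc2C1=O)C(C)(Cc1cc(C(=O)OC)cc(O[Si](C)(C)C(C)(C)C)c1O[Si](C)(C)C(C)(C)C)[C@@H](C)CC/C(C)=C/CCCC#C | intermediate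
22 | methyl 3,4-bis[(tert-butyldimethylsilyl)oxy]-5-{[(1R,2S,4aS,8aS)-1,2,4a-trimethyl-5-methylidenedecahydronaphthalen-1-yl]methyl}benzoate | C=C1CCC[C@H]2[C@](C)(Cc3cc(C(=O)OC)cc(O[Si](C)(C)C(C)(C)C)c3O[Si](C)(C)C(C)(C)C)[C@@H](C)CC[C@]12C | intermediate
23 | dictyoceratin A, methyl 3,4-dihydroxy-5-{[(1R,2S,4aS,8aS)-1,2,4a-trimethyl-5-methylidenedecahydronaphthalen-1-yl]methyl}benzoate | C=C1CCC[C@H]2[C@](C)(Cc3cc(C(=O)OC)cc(O)c3O)[C@@H](C)CC[C@]12C | target

**Step count and risks**

Total step count: 15. Longest linear sequence: 11 steps (steps 1–7 and 12–15); fragment 2 takes steps 8–11.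

Steps most likely to fail:

Step 14. What may go wrong: hydrogen-atom transfer to the tertiary radical before the slow 6-endo closure; incomplete discrimination between methyl and arylmethyl at the planar radical carbon; or closure of ring A from the wrong face. Fallback (ionic closure of ring B, then radical closure of ring A): setting out from acid 20, Kochi chlorodecarboxylation (Pb(OAc)4, LiCl, benzene, 80 °C) should give the tertiary chloride methyl 3,4-bis[(tert-butyldimethylsilyl)oxy]-5-[(2RS,3S,6E)-2-chloro-2,3,6-trimethyldodec-6-en-11-yn-1-yl]benzoate F1. Ionisation with SnCl4 (CH2Cl2, −78 °C) should induce a chair cation–olefin 6-endo closure onto the E alkene, with chloride return at the new tertiary centre, to give the monocyclic chloride methyl 3,4-bis[(tert-butyldimethylsilyl)oxy]-5-{[(1R,2S,6S)-5-chloro-1,2,5-trimethyl-6-(pent-4-yn-1-yl)cyclohexyl]methyl}benzoate F2. Slow addition of Bu3SnH (AIBN, benzene, 80 °C) should then generate the ring radical, which closes 6-exo-dig onto the alkyne and is reduced at the vinyl stage, so that the route is rejoined at 22.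

Step 12. What may go wrong: sluggish C-alkylation at the hindered enediolate carbon, so that attack of the strongly basic polyanion on the aryl ester or C-benzylation of the acetylide takes over. Fallback (mono-anionic ester enolate carrying an ester that is cleaved under neutral conditions): setting out from acid 13, esterification (allyl bromide, K2CO3, DMF) should give prop-2-en-1-yl (2RS,3S,6E)-2,3,6-trimethyldodec-6-en-11-ynoate F3. Deprotonation with LiN(i-Pr)2 (2.1 equiv, THF, −78 °C, kept cold to avoid Ireland–Claisen rearrangement) should give the dilithium enolate–acetylide F4, which is alkylated with 18 to prop-2-en-1-yl (2RS,3S,6E)-2-({2,3-bis[(tert-butyldimethylsilyl)oxy]-5-(methoxycarbonyl)phenyl}methyl)-2,3,6-trimethyldodec-6-en-11-ynoate F5. Deallylation with Pd(PPh3)4 and morpholine in THF, which should leave the aryl methyl ester and the silyl ethers alone, returns to the route at 20.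

Step 5. What may go wrong: insufficient facial discrimination by the catalyst, or slow conjugate addition with competing 1,2-addition to the ester. Fallback (auxiliary control in place of catalyst control): setting out from enoate 9, hydrolysis with Me3SnOH (1,2-dichloroethane, 80 °C; the alkynylsilane should survive) gives (2E,6E)-6-methyl-12-(trimethylsilyl)dodeca-2,6-dien-11-ynoic acid F6. Coupling with (4R)-4-phenyl-1,3-oxazolidin-2-one (DCC, DMAP, CH2Cl2) should give (4R)-3-[(2E,6E)-6-methyl-12-(trimethylsilyl)dodeca-2,6-dien-11-ynoyl]-4-phenyl-1,3-oxazolidin-2-one F7. Addition of the methylcopper reagent from MeMgBr and CuBr·SMe2 (THF/Me2S, −20 °C) to the chelated s-cis conformer, anti to the phenyl group, should give (4R)-3-[(3S,6E)-3,6-dimethyl-12-(trimethylsilyl)dodec-6-en-11-ynoyl]-4-phenyl-1,3-oxazolidin-2-one F8, separable from its epimer. Methanolysis (NaOMe, MeOH, 0 °C) releases the auxiliary and returns to the route at 10.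

Further compounds
F1 | step 14 | methyl 3,4-bis[(tert-butyldimethylsilyl)oxy]-5-[(2RS,3S,6E)-2-chloro-2,3,6-trimethyldodec-6-en-11-yn-1-yl]benzoate | COC(=O)c1cc(CC(C)(Cl)[C@@H](C)CC/C(C)=C/CCCC#C)c(O[Si](C)(C)C(C)(C)C)c(O[Si](C)(C)C(C)(C)C)c1
F2 | step 14 | methyl 3,4-bis[(tert-butyldimethylsilyl)oxy]-5-{[(1R,2S,6S)-5-chloro-1,2,5-trimethyl-6-(pent-4-yn-1-yl)cyclohexyl]methyl}benzoate (both epimers at the chlorine-bearing carbon) | C#CCCC[C@H]1[C@](C)(Cc2cc(C(=O)OC)cc(O[Si](C)(C)C(C)(C)C)c2O[Si](C)(C)C(C)(C)C)[C@@H](C)CCC1(C)Cl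
F3 | step 12 | prop-2-en-1-yl (2RS,3S,6E)-2,3,6-trimethyldodec-6-en-11-ynoate | C=CCOC(=O)C(C)[C@@H](C)CC/C(C)=C/CCCC#C
F4 | step 12 | dilithium enolate–acetylide of F3 | C=CCOC(O[Li])=C(C)[C@@H](C)CC/C(C)=C/CCCC#C[Li]
F5 | step 12 | prop-2-en-1-yl (2RS,3S,6E)-2-({2,3-bis[(tert-butyldimethylsilyl)oxy]-5-(methoxycarbonyl)phenyl}methyl)-2,3,6-trimethyldodec-6-en-11-ynoate | C=CCOC(=O)C(C)(Cc1cc(C(=O)OC)cc(O[Si](C)(C)C(C)(C)C)c1O[Si](C)(C)C(C)(C)C)[C@@H](C)CC/C(C)=C/CCCC#C
F6 | step 5 | (2E,6E)-6-methyl-12-(trimethylsilyl)dodeca-2,6-dien-11-ynoic acid | OC(=O)/C=C/CC/C(C)=C/CCCC#C[Si](C)(C)C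
F7 | step 5 | (4R)-3-[(2E,6E)-6-methyl-12-(trimethylsilyl)dodeca-2,6-dien-11-ynoyl]-4-phenyl-1,3-oxazolidin-2-one | O=C(/C=C/CC/C(C)=C/CCCC#C[Si](C)(C)C)N1C(=O)OC[C@H]1c1ccccc1
F8 | step 5 | (4R)-3-[(3S,6E)-3,6-dimethyl-12-(trimethylsilyl)dodec-6-en-11-ynoyl]-4-phenyl-1,3-oxazolidin-2-one | O=C(C[C@@H](C)CC/C(C)=C/CCCC#C[Si](C)(C)C)N1C(=O)OC[C@H]1c1ccccc1
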